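**Retrosynthetic overview**

- The target is opened at the C5'–isobutyryl bond of ring B (Friedel–Crafts acylation at the only free ring carbon) and at four benzyl ethers (hydrogenolysis).
- The strategy rests on ring A: O at C1, C3, C5 alternates with C at C2, C4, C6, the C1 methoxy is para to the C4 acetyl, and the acetyl sits between two oxygens. Ring A is cut at C5–C6 and C3–C4 into a 1,3-dimethoxy-2-methyl-1-silyloxydiene (C3–C2–C1–C6, carrying the ring B methylene at its CH terminus) and 4-(benzyloxy)but-3-yn-2-one (C5–C4); loss of methanol aromatises the adduct.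
- The diene comes from a β-methoxy enoate, this from a β-keto ester, and this from aldol addition of the methyl 2-methylacetoacetate dianion to the ring B aldehyde followed by ionic deoxygenation.
- The ring B aldehyde comes from 1,3,5-tris(benzyloxy)benzene (formylation, isobutyl Grignard addition, ionic reduction, formylation); the ynone comes from benzyl alcohol, trichloroethylene and N-methoxy-N-methylacetamide.
- Ring order: ring B is bought as an arene; ring A is the only ring made (step 11).

Key step: step 11

**Remarks on the chemistry**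

- Numbering: ring A is C1 (OMe), C2 (Me), C3 (OH), C4 (acetyl), C5 (OH), C6 (CH2); ring B is C1' (CH2), C2'/C4'/C6' (OH), C3' (3-methylbutyl), C5' (isobutyryl). The target has no stereocentre; racemic, diastereomeric and E/Z intermediates all converge.
- The C5 oxygen of ring A is carried as a benzyl ether. A second alkyl ether ortho to an acetyl group whose carbonyl is already chelated to the C3 oxygen is not expected to be cleaved cleanly by BCl3, and harsher Lewis acids would endanger the hindered C1 methyl ether; hydrogenolysis removes all four benzyl groups together.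
- 2,4,6-Trialkoxybenzyl halides ionise and self-condense readily. The bond from the ring B methylene to the acetoacetate chain is therefore made by aldol addition to the aldehyde and ionic deoxygenation, not by alkylation with a benzyl bromide.

**Route**

Step 1
Reactants: 1 1,3,5-tris(benzyloxy)benzene
Product: 3 2,4,6-tris(benzyloxy)benzaldehyde, via iminium chloride 2 (not isolated)
Conditions: POCl3, DMF, 0 → 23 °C; then ice/H2O
Reagents that add atoms: N,N-dimethylformamide CN(C)C=O; water O
Why: Vilsmeier–Haack formylation of a strongly activated arene whose three free positions are equivalent, so a single aldehyde should form after hydrolysis of iminium salt 2.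

Step 2
Reactants: 3 2,4,6-tris(benzyloxy)benzaldehyde
Product: 4 3-methyl-1-[2,4,6-tris(benzyloxy)phenyl]butan-1-ol (racemic)
Conditions: i-BuMgBr, THF, 0 °C; aq. NH4Cl
Reagents that add atoms: isobutylmagnesium bromide CC(C)C[Mg]Br
Why: Grignard addition to the aldehyde; the carbinol centre is formed racemic and is removed in step 3.

Step 3
Reactants: 4 3-methyl-1-[2,4,6-tris(benzyloxy)phenyl]butan-1-ol
Product: 5 1,3,5-tris(benzyloxy)-2-(3-methylbutyl)benzene
Conditions: Et3SiH, TFA, CH2Cl2, −20 → 0 °C
Reagents that add atoms: none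
Why: Ionic hydrogenation: the benzylic alcohol ionises under mild acid to a cation stabilised by three ortho/para oxygens and is reduced by the silane, while aryl benzyl ethers should tolerate brief cold TFA.

Step 4
Reactants: 5 1,3,5-tris(benzyloxy)-2-(3-methylbutyl)benzene
Product: 7 2,4,6-tris(benzyloxy)-3-(3-methylbutyl)benzaldehyde, via iminium chloride 6 (not isolated)
Conditions: POCl3, DMF, 0 → 40 °C; then ice/H2O
Reagents that add atoms: N,N-dimethylformamide CN(C)C=O; water O
Why: Second Vilsmeier–Haack formylation; the two remaining ring positions are related by symmetry, so only one regioisomer is possible.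

Step 5
Reactants: 7 2,4,6-tris(benzyloxy)-3-(3-methylbutyl)benzaldehyde; 8 methyl 2-methyl-3-oxobutanoate
Product: 10 methyl 5-hydroxy-2-methyl-3-oxo-5-[2,4,6-tris(benzyloxy)-3-(3-methylbutyl)phenyl]pentanoate (diastereomer mixture), via dianion 9 (not isolated)
Conditions: 8, NaH, THF, 0 °C; n-BuLi, 0 °C; then 7, −78 °C; AcOH, −78 °C
Reagents that add atoms: none
Why: Huckin–Weiler dianion aldol addition: the terminal carbanion of dianion 9 is its most nucleophilic site and adds to the non-enolisable aldehyde; both new stereocentres are uncontrolled and are erased in steps 6 and 7.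

Step 6
Reactants: 10 methyl 5-hydroxy-2-methyl-3-oxo-5-[2,4,6-tris(benzyloxy)-3-(3-methylbutyl)phenyl]pentanoate
Product: 11 methyl 2-methyl-3-oxo-5-[2,4,6-tris(benzyloxy)-3-(3-methylbutyl)phenyl]pentanoate
Conditions: Et3SiH (excess), TFA, CH2Cl2 (dilute), −20 → 0 °C
Reagents that add atoms: none
Why: Ionic hydrogenation of the trialkoxybenzylic alcohol as in step 3; the β-keto ester is inert to the silane, and any enone formed by elimination is reduced through the same cation.

Step 7
Reactants: 11 methyl 2-methyl-3-oxo-5-[2,4,6-tris(benzyloxy)-3-(3-methylbutyl)phenyl]pentanoate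
Product: 13 methyl 3-methoxy-2-methyl-5-[2,4,6-tris(benzyloxy)-3-(3-methylbutyl)phenyl]pent-2-enoate (E/Z mixture), via dimethyl ketal 12 (not isolated)
Conditions: HC(OMe)3, MeOH, TsOH·H2O (cat.), 23 → 50 °C
Reagents that add atoms: trimethyl orthoformate COC(OC)OC; methanol CO
Why: Acid-catalysed ketalisation with orthoformate and loss of methanol to the conjugated β-methoxy enoate, the standard O-methylation of β-keto esters for this diene class; either geometry leads to the same dienolate in step 8.

Step 8
Reactants: 13 methyl 3-methoxy-2-methyl-5-[2,4,6-tris(benzyloxy)-3-(3-methylbutyl)phenyl]pent-2-enoate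
Product: 15 1,3-dimethoxy-2-methyl-1-(trimethylsilyloxy)-5-[2,4,6-tris(benzyloxy)-3-(3-methylbutyl)phenyl]penta-1,3-diene (geometric mixture), via lithium dienolate 14 (not isolated)
Conditions: LDA (LiN(i-Pr)2), THF, −78 °C; Me3SiCl, −78 → 0 °C; pentane, filtration, used crude
Reagents that add atoms: chlorotrimethylsilane C[Si](C)(C)Cl
Why: γ-Deprotonation of the β-methoxy enoate (the α-carbon has no hydrogen) gives the extended dienolate 14, which is silylated on oxygen to the ketene acetal diene, as in the usual preparation of 1,3-dialkoxy-1-silyloxybutadienes.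

Step 9
Reactants: 16 benzyl alcohol; 17 trichloroethylene
Product: 19 (E)-benzyl 1,2-dichlorovinyl ether, via dichloroacetylene 18 (not isolated)
Conditions: KH, THF, 0 °C; then Cl2C=CHCl, −50 → 23 °C
Reagents that add atoms: none
Why: Greene synthesis of dichlorovinyl ethers: base converts trichloroethylene into dichloroacetylene 18, and anti addition of alkoxide and proton across it gives the (E)-ether.

Step 10
Reactants: 19 (E)-benzyl 1,2-dichlorovinyl ether
Product: 22 4-(benzyloxy)but-3-yn-2-one, via benzyl chloroethynyl ether 20 (not isolated), via lithium benzyloxyacetylide 21 (not isolated)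
Conditions: n-BuLi (2.2 equiv.), THF, −78 °C; MeC(O)N(OMe)Me, −78 → −20 °C; cold aq. NH4Cl; kept cold, used at once
Reagents that add atoms: N-methoxy-N-methylacetamide CON(C)C(C)=O
Why: Elimination to chloroalkyne 20 and chlorine–lithium exchange give alkoxyacetylide 21, which is acylated by the Weinreb amide; the chelated tetrahedral adduct prevents a second addition.

Step 11
Reactants: 15 1,3-dimethoxy-2-methyl-1-(trimethylsilyloxy)-5-[2,4,6-tris(benzyloxy)-3-(3-methylbutyl)phenyl]penta-1,3-diene; 22 4-(benzyloxy)but-3-yn-2-one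
Product: 25 1-[2-(benzyloxy)-6-hydroxy-4-methoxy-5-methyl-3-{[2,4,6-tris(benzyloxy)-3-(3-methylbutyl)phenyl]methyl}phenyl]ethanone, via cyclohexa-1,4-diene cycloadduct 23 (not isolated), via aryl trimethylsilyl ether 24 (not isolated)
Conditions: 22 (1.5 equiv.), PhMe (2 M), 0 → 23 °C, 48 h; then 1 M HCl, THF, 0 °C
Reagents that add atoms: none
Why: Proposed new method: the ketene-acetal diene 15 should attack through its CH terminus (C4 of the diene, the future C6 of ring A) the benzyloxy-bearing β-carbon of ynone 22 while its acetal carbon bonds to the acetyl-bearing α-carbon, either in one asynchronous [4+2] event or as a Mukaiyama–Michael addition whose allenolate/silyloxycarbenium pair collapses at once, giving cyclohexa-1,4-diene 23. The closest known reaction type is the Diels–Alder/aromatisation of 1,3-dialkoxy-1-silyloxybutadienes with propiolates and alkynyl ketones to resorcinol derivatives; a β-alkoxy alkynyl ketone has not been used in this role, and because its push–pull triple bond is a weaker electrophile the reaction is run concentrated and without a Lewis acid, which would destroy both partners. Ring A is closed as a [4+2] cycloaddition, or in the stepwise picture by 6-(enolexo)-exo-trig attack of the allenolate carbon on the carbenium carbon, forming C5–C6 and C3–C4. No stereocentre survives: 23 loses methanol by 1,4-elimination (H at C6, OMe at C3) to aryl silyl ether 24, and dilute acid frees the C3 phenol, which is hydrogen-bonded to the acetyl group. The step needs a single orientation of the ynone, and both substituents of the triple bond secure it: carbonyl and benzyloxy group polarise it in the same sense, so the oxygen-bearing carbon is the only electrophilic site and meets the diene terminus with the largest HOMO coefficient, which places the acetyl between two oxygens and para to the methoxy group.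

Step 12
Reactants: 25 1-[2-(benzyloxy)-6-hydroxy-4-methoxy-5-methyl-3-{[2,4,6-tris(benzyloxy)-3-(3-methylbutyl)phenyl]methyl}phenyl]ethanone
Product: 26 1-[2,6-dihydroxy-4-methoxy-3-methyl-5-{[2,4,6-trihydroxy-3-(3-methylbutyl)phenyl]methyl}phenyl]ethanone
Conditions: H2 (1 atm), 10% Pd/C, EtOAc/MeOH, 23 °C; handled under argon
Reagents that add atoms: none
Why: Hydrogenolysis of four aryl benzyl ethers on Pd/C; the hydrogen-bonded aryl ketone, the methyl ether and the diarylmethane should be inert at atmospheric pressure.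

Step 13
Reactants: 26 1-[2,6-dihydroxy-4-methoxy-3-methyl-5-{[2,4,6-trihydroxy-3-(3-methylbutyl)phenyl]methyl}phenyl]ethanone
Product: 27 1-[3-(3-acetyl-2,4-dihydroxy-6-methoxy-5-methylbenzyl)-2,4,6-trihydroxy-5-(3-methylbutyl)phenyl]-2-methylpropan-1-one (CNP0238575.0)
Conditions: i-PrCOCl (1.1 equiv.), AlCl3 (6 equiv.), CH2Cl2/MeNO2, 0 → 23 °C; 1 M HCl
Reagents that add atoms: isobutyryl chloride CC(C)C(Cl)=O
Why: Friedel–Crafts acylation of an alkylphloroglucinol: C5' is the only unsubstituted aromatic carbon in the molecule, and any aryl ester formed first should be carried to the same ketone by Fries rearrangement under AlCl3.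

**Compound list**

1 | 1,3,5-tris(benzyloxy)benzene | c1c(OCc2ccccc2)cc(OCc2ccccc2)cc1OCc1ccccc1 | starting material
2 | N-{[2,4,6-tris(benzyloxy)phenyl]methylidene}-N-methylmethanaminium chloride | C[N+](C)=Cc1c(OCc2ccccc2)cc(OCc2ccccc2)cc1OCc1ccccc1.[Cl-] | intermediate (not isolated)
3 | 2,4,6-tris(benzyloxy)benzaldehyde | O=Cc1c(OCc2ccccc2)cc(OCc2ccccc2)cc1OCc1ccccc1 | intermediate
4 | 3-methyl-1-[2,4,6-tris(benzyloxy)phenyl]butan-1-ol (racemic) | CC(C)CC(O)c1c(OCc2ccccc2)cc(OCc2ccccc2)cc1OCc1ccccc1 | intermediate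
5 | 1,3,5-tris(benzyloxy)-2-(3-methylbutyl)benzene | CC(C)CCc1c(OCc2ccccc2)cc(OCc2ccccc2)cc1OCc1ccccc1 | intermediate
6 | N-{[2,4,6-tris(benzyloxy)-3-(3-methylbutyl)phenyl]methylidene}-N-methylmethanaminium chloride | C[N+](C)=Cc1c(OCc2ccccc2)c(CCC(C)C)c(OCc2ccccc2)cc1OCc1ccccc1.[Cl-] | intermediate (not isolated)
7 | 2,4,6-tris(benzyloxy)-3-(3-methylbutyl)benzaldehyde | O=Cc1c(OCc2ccccc2)c(CCC(C)C)c(OCc2ccccc2)cc1OCc1ccccc1 | intermediate
8 | methyl 2-methyl-3-oxobutanoate (methyl 2-methylacetoacetate) | COC(=O)C(C)C(C)=O | starting material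
9 | sodium lithium dianion of methyl 2-methyl-3-oxobutanoate | [Na+].[Li+].[CH2-]C(=O)[C-](C)C(=O)OC | intermediate (not isolated)
10 | methyl 5-hydroxy-2-methyl-3-oxo-5-[2,4,6-tris(benzyloxy)-3-(3-methylbutyl)phenyl]pentanoate (diastereomer mixture) | COC(=O)C(C)C(=O)CC(O)c1c(OCc2ccccc2)c(CCC(C)C)c(OCc2ccccc2)cc1OCc1ccccc1 | intermediate
11 | methyl 2-methyl-3-oxo-5-[2,4,6-tris(benzyloxy)-3-(3-methylbutyl)phenyl]pentanoate | COC(=O)C(C)C(=O)CCc1c(OCc2ccccc2)c(CCC(C)C)c(OCc2ccccc2)cc1OCc1ccccc1 | intermediate
12 | methyl 3,3-dimethoxy-2-methyl-5-[2,4,6-tris(benzyloxy)-3-(3-methylbutyl)phenyl]pentanoate | COC(=O)C(C)C(OC)(OC)CCc1c(OCc2ccccc2)c(CCC(C)C)c(OCc2ccccc2)cc1OCc1ccccc1 | intermediate (not isolated)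
13 | methyl 3-methoxy-2-methyl-5-[2,4,6-tris(benzyloxy)-3-(3-methylbutyl)phenyl]pent-2-enoate (E/Z mixture) | COC(=O)C(C)=C(OC)CCc1c(OCc2ccccc2)c(CCC(C)C)c(OCc2ccccc2)cc1OCc1ccccc1 | intermediate
14 | lithium dienolate of 13 | [Li+].[O-]C(OC)=C(C)C(OC)=CCc1c(OCc2ccccc2)c(CCC(C)C)c(OCc2ccccc2)cc1OCc1ccccc1 | intermediate (not isolated)
15 | 1,3-dimethoxy-2-methyl-1-(trimethylsilyloxy)-5-[2,4,6-tris(benzyloxy)-3-(3-methylbutyl)phenyl]penta-1,3-diene (geometric mixture) | COC(O[Si](C)(C)C)=C(C)C(OC)=CCc1c(OCc2ccccc2)c(CCC(C)C)c(OCc2ccccc2)cc1OCc1ccccc1 | intermediate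
16 | benzyl alcohol | OCc1ccccc1 | starting material
17 | trichloroethylene | ClC=C(Cl)Cl | starting material
18 | dichloroacetylene | ClC#CCl | intermediate (not isolated)
19 | (E)-benzyl 1,2-dichlorovinyl ether | Cl/C=C(/Cl)OCc1ccccc1 | intermediate
20 | benzyl chloroethynyl ether | ClC#COCc1ccccc1 | intermediate (not isolated)
21 | lithium (benzyloxy)acetylide | [Li]C#COCc1ccccc1 | intermediate (not isolated)
22 | 4-(benzyloxy)but-3-yn-2-one | CC(=O)C#COCc1ccccc1 | intermediate
23 | 1-[2-(benzyloxy)-4,6-dimethoxy-5-methyl-3-{[2,4,6-tris(benzyloxy)-3-(3-methylbutyl)phenyl]methyl}-6-(trimethylsilyloxy)cyclohexa-1,4-dien-1-yl]ethanone (diastereomer mixture) | COC1(O[Si](C)(C)C)C(C)=C(OC)C(Cc2c(OCc3ccccc3)c(CCC(C)C)c(OCc3ccccc3)cc2OCc2ccccc2)C(OCc2ccccc2)=C1C(C)=O | intermediate (not isolated)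
24 | 1-[2-(benzyloxy)-4-methoxy-5-methyl-3-{[2,4,6-tris(benzyloxy)-3-(3-methylbutyl)phenyl]methyl}-6-(trimethylsilyloxy)phenyl]ethanone | CC(=O)c1c(O[Si](C)(C)C)c(C)c(OC)c(Cc2c(OCc3ccccc3)c(CCC(C)C)c(OCc3ccccc3)cc2OCc2ccccc2)c1OCc1ccccc1 | intermediate (not isolated)
25 | 1-[2-(benzyloxy)-6-hydroxy-4-methoxy-5-methyl-3-{[2,4,6-tris(benzyloxy)-3-(3-methylbutyl)phenyl]methyl}phenyl]ethanone | CC(=O)c1c(O)c(C)c(OC)c(Cc2c(OCc3ccccc3)c(CCC(C)C)c(OCc3ccccc3)cc2OCc2ccccc2)c1OCc1ccccc1 | intermediate
26 | 1-[2,6-dihydroxy-4-methoxy-3-methyl-5-{[2,4,6-trihydroxy-3-(3-methylbutyl)phenyl]methyl}phenyl]ethanone | COc1c(C)c(O)c(C(C)=O)c(O)c1Cc1c(O)c(CCC(C)C)c(O)cc1O | intermediate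
27 | 1-[3-(3-acetyl-2,4-dihydroxy-6-methoxy-5-methylbenzyl)-2,4,6-trihydroxy-5-(3-methylbutyl)phenyl]-2-methylpropan-1-one (CNP0238575.0) | COc1c(C)c(O)c(C(C)=O)c(O)c1Cc1c(O)c(CCC(C)C)c(O)c(C(=O)C(C)C)c1O | target

**Step count**

Total: 13 steps. Longest linear sequence: 11 steps (steps 1–8, then 11–13); the ynone branch (steps 9–10) joins at step 11.

**Steps most likely to fail**

Step 11 (key step). The donor-substituted triple bond may react too slowly with the diene. Meanwhile the benzyl ynol ether can undergo sigmatropic rearrangement or hydration, the diene can be protodesilylated by adventitious acid, or [2+2] addition can take over from ring closure. The fallback uses known chemistry, sets out from enoate 13 and returns at pentaphenol 26. The lithium dienolate of 13 (LDA, 2.2 equiv., THF, −78 °C) is acylated at its γ-carbon with N-methoxy-N-methyl-2-(2-methyl-1,3-dioxolan-2-yl)acetamide F1, itself made from commercial ethyl (2-methyl-1,3-dioxolan-2-yl)acetate with MeNHOMe·HCl and i-PrMgCl. This should give methyl 3-methoxy-2-methyl-6-(2-methyl-1,3-dioxolan-2-yl)-5-oxo-4-{[2,4,6-tris(benzyloxy)-3-(3-methylbutyl)phenyl]methyl}hex-2-enoate F2. Dilute HCl in THF unmasks the 1,3-diketone, methyl 3-methoxy-2-methyl-5,7-dioxo-4-{[2,4,6-tris(benzyloxy)-3-(3-methylbutyl)phenyl]methyl}oct-2-enoate F3. NaOMe in MeOH then closes ring A by intramolecular Claisen condensation of the diketone carbanion onto the ester (the classical acylresorcinol cyclisation; the enoate geometry equilibrates through the dienolate). The product is 1-[2,6-dihydroxy-4-methoxy-3-methyl-5-{[2,4,6-tris(benzyloxy)-3-(3-methylbutyl)phenyl]methyl}phenyl]ethanone F4. Hydrogenolysis (H2, Pd/C) of its three benzyl ethers gives 26.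

Step 13. Strong Lewis acid may protonate ring B at the bridge carbon and so cleave or redistribute the diarylmethane. Esterification of the five phenols may outrun ring acylation, and the C1 methyl ether may be lost. The fallback sets out from 26 and returns at 27 by a Houben–Hoesch reaction. Isobutyronitrile, ZnCl2 and dry HCl in Et2O at 0 °C should convert 26 by C-selective attack of the nitrilium species at C5' into 1-[3-(3-acetyl-2,4-dihydroxy-6-methoxy-5-methylbenzyl)-2,4,6-trihydroxy-5-(3-methylbutyl)phenyl]-2-methylpropan-1-iminium chloride F5. Warm water hydrolyses this salt to 27; no acylium ion, no aluminium reagent and no ester by-product are involved.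

Step 10. The alkoxy ynone may be hydrated or decomposed while the tetrahedral adduct is released in aqueous medium, and the benzylic position may be metallated in competition. The fallback sets out from 19 and returns at 22. Acetylide 21, generated as before, is added to acetaldehyde at −78 °C to give 4-(benzyloxy)but-3-yn-2-ol F6 (racemic, basic work-up). This alcohol is oxidised with activated MnO2 in CH2Cl2 at 0 °C, and the filtrate containing 22 is used directly, so the ynone never meets aqueous acid.

**Further compounds**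

F1 | step 11 | N-methoxy-N-methyl-2-(2-methyl-1,3-dioxolan-2-yl)acetamide | CON(C)C(=O)CC1(C)OCCO1
F2 | step 11 | methyl 3-methoxy-2-methyl-6-(2-methyl-1,3-dioxolan-2-yl)-5-oxo-4-{[2,4,6-tris(benzyloxy)-3-(3-methylbutyl)phenyl]methyl}hex-2-enoate | COC(=O)C(C)=C(OC)C(Cc1c(OCc2ccccc2)c(CCC(C)C)c(OCc2ccccc2)cc1OCc1ccccc1)C(=O)CC1(C)OCCO1
F3 | step 11 | methyl 3-methoxy-2-methyl-5,7-dioxo-4-{[2,4,6-tris(benzyloxy)-3-(3-methylbutyl)phenyl]methyl}oct-2-enoate | COC(=O)C(C)=C(OC)C(Cc1c(OCc2ccccc2)c(CCC(C)C)c(OCc2ccccc2)cc1OCc1ccccc1)C(=O)CC(C)=O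
F4 | step 11 | 1-[2,6-dihydroxy-4-methoxy-3-methyl-5-{[2,4,6-tris(benzyloxy)-3-(3-methylbutyl)phenyl]methyl}phenyl]ethanone | COc1c(C)c(O)c(C(C)=O)c(O)c1Cc1c(OCc2ccccc2)c(CCC(C)C)c(OCc2ccccc2)cc1OCc1ccccc1
F5 | step 13 | 1-[3-(3-acetyl-2,4-dihydroxy-6-methoxy-5-methylbenzyl)-2,4,6-trihydroxy-5-(3-methylbutyl)phenyl]-2-methylpropan-1-iminium chloride | CC(C)C(=[NH2+])c1c(O)c(CCC(C)C)c(O)c(Cc2c(O)c(C(C)=O)c(O)c(C)c2OC)c1O.[Cl-]
F6 | step 10 | 4-(benzyloxy)but-3-yn-2-ol (racemic) | CC(O)C#COCc1ccccc1
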